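## Retrosynthetic overview

1. Target (2R,3S,3aS,5R; aryl, methyl, allyl and 5-OMe all on one face) ⇐ all-cis 4,5-dehydro dienone, by conjugate hydride to C4 and kinetic protonation at C5.
2. All-cis dienone ⇐ ring-opened hydroxy vinylogous acid by C2–O closure with inversion; that acid ⇐ the 2,3-trans cycloadduct by saponification (C2 untouched). Closure of the free benzylic cation gives 2,3-trans, whereas the target is 2,3-cis.
3. trans Cycloadduct ⇐ one-step union of the two C6C3 units as in the plant: oxidised 2-allyl-4,5-dimethoxyphenol (para-quinone monoketal) plus (E)-isoelemicin, formal [3+2], under a chiral Brønsted acid. This sets C3 and the quaternary C3a.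
4. Building blocks ⇐ 3,4-dimethoxyphenol (O-allylation, Claisen, oxidative ketalisation) and 5-bromo-1,2,3-trimethoxybenzene (Suzuki).
5. Ring order: both six-membered rings are bought; the dihydrofuran ring is the only ring made (cycloaddition), then opened and reclosed once to invert C2.

The enantiomer of the acid catalyst that gives the (2S,3S,3aR) series is identified from the first run.

## Route

Step 1
Reactants: 1 3,4-dimethoxyphenol; 2 allyl bromide
Product: 3 4-(allyloxy)-1,2-dimethoxybenzene
Conditions: K2CO3, acetone, reflux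
Reagents that add atoms: none
Why: Williamson ether synthesis, the phenoxide displacing bromide from the allylic halide (SN2); no stereocentre.

Step 2
Reactants: 3 4-(allyloxy)-1,2-dimethoxybenzene
Product: 4 2-allyl-4,5-dimethoxyphenol
Conditions: PhNEt2, 190 °C
Reagents that add atoms: none
Why: Aromatic Claisen rearrangement ([3,3]-sigmatropic) delivers the allyl group to the free ortho carbon rather than the one flanked by a methoxy group, then tautomerises to the phenol; no stereocentre.

Step 3
Reactants: 4 2-allyl-4,5-dimethoxyphenol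
Product: 5 2-allyl-4,4,5-trimethoxycyclohexa-2,5-dien-1-one (para-quinone monoketal)
Conditions: PhI(OAc)2, MeOH, 0 °C
Reagents that add atoms: methanol, CO
Why: Oxidative dearomatisation of a para-methoxyphenol by trivalent iodine in methanol adds methoxide para to the phenol oxygen and leaves the allyl group alone; no stereocentre.

Step 4
Reactants: 6 5-bromo-1,2,3-trimethoxybenzene; 7 (E)-4,4,5,5-tetramethyl-2-(prop-1-en-1-yl)-1,3,2-dioxaborolane
Product: 8 (E)-isoelemicin, 1,2,3-trimethoxy-5-[(E)-prop-1-en-1-yl]benzene
Conditions: Pd(PPh3)4 (3 mol%), K2CO3, 1,4-dioxane/H2O, 90 °C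
Reagents that add atoms: none
Why: Suzuki–Miyaura coupling on zerovalent palladium transfers the propenyl group with retention of the E geometry that step 5 needs.

Step 5
Reactants: 5 2-allyl-4,4,5-trimethoxycyclohexa-2,5-dien-1-one; 8 (E)-isoelemicin (1.5 equiv)
Product: 10 (2S,3S,3aR)-3a-allyl-5-methoxy-3-methyl-2-(3,4,5-trimethoxyphenyl)-3,3a-dihydro-1-benzofuran-6(2H)-one, via C6 dimethyl ketal 9 (not isolated)
Conditions: 3,3′-bis(2,4,6-triisopropylphenyl)-1,1′-binaphthyl-2,2′-diyl N-triflylphosphoramide (C51H57F3NO5PS, 5 mol%, antipode chosen for the (2S,3S,3aR) product), CH2Cl2, −78 to −30 °C; then H2O/THF, 0 °C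
Reagents that add atoms: water, O
Why: Proposed new method: the acid ionises the ketal to the 2-allyl-4,5-dimethoxyphenoxonium (O-methyl oxocarbenium) ion held as a contact ion pair with the chiral phosphoramidate; the E-alkene adds suprafacially, C8 to the allyl-bearing carbon and the benzylic carbon to the carbonyl oxygen (formal [3+2] cycloaddition of an oxidised allylphenol with a propenylbenzene), with the aryl group stacked over the cation so that 3-Me is cis to allyl and 2-Ar trans to both, while the anion blocks one face of the planar cation to give 3S,3aR; released methanol traps the product oxocarbenium as ketal 9 and returns the proton, and water unmasks the C6 ketone; the closest known reaction type is the racemic acid-promoted cycloaddition of quinone monoketals with (E)-propenylbenzenes, together with chiral-phosphoric-acid [3+2] couplings of quinone monoimides with styrenes.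

Step 6
Reactants: 10 (2S,3S,3aR)-3a-allyl-5-methoxy-3-methyl-2-(3,4,5-trimethoxyphenyl)-3,3a-dihydro-1-benzofuran-6(2H)-one
Product: 11 (6R)-6-allyl-3-hydroxy-6-[(1S,2S)-1-hydroxy-1-(3,4,5-trimethoxyphenyl)propan-2-yl]-4-methoxycyclohexa-2,4-dien-1-one
Conditions: LiOH, THF/H2O, 0 to 40 °C; then 1 M HCl to pH 4, 0 °C
Reagents that add atoms: lithium hydroxide, [Li+].[OH-]
Why: Vinylogous ester saponification: hydroxide adds to C7a (addition–elimination) and the ring oxygen leaves on C2, so the C2–O bond is never broken and the benzylic centre keeps its configuration; formation of the vinylogous carboxylate makes the opening irreversible.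

Step 7
Reactants: 11 (6R)-6-allyl-3-hydroxy-6-[(1S,2S)-1-hydroxy-1-(3,4,5-trimethoxyphenyl)propan-2-yl]-4-methoxycyclohexa-2,4-dien-1-one
Product: 12 (2R,3S,3aR)-3a-allyl-5-methoxy-3-methyl-2-(3,4,5-trimethoxyphenyl)-3,3a-dihydro-1-benzofuran-6(2H)-one (aryl, methyl and allyl all cis)
Conditions: PPh3, DIAD, THF, −20 to 0 °C (11 added slowly to the preformed betaine)
Reagents that add atoms: none
Why: Intramolecular Mitsunobu etherification: the vinylogous acid (pKa about 5) protonates the betaine, the benzylic alcohol is activated as its oxyphosphonium ion and the enolate oxygen displaces it 5-exo-tet with inversion, turning the 1S carbinol into 2R; O-alkylation is the enolate ring closure allowed here, and this closes the same C2–O bond with the same nucleophile as the cycloaddition.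

Step 8
Reactants: 12 (2R,3S,3aR)-3a-allyl-5-methoxy-3-methyl-2-(3,4,5-trimethoxyphenyl)-3,3a-dihydro-1-benzofuran-6(2H)-one
Product: 14 target, via silyl enol ether 13 (not isolated)
Conditions: [(Ph3P)CuH]6 (5 mol%), PhMe2SiH, toluene, 0 °C to rt; then Bu4NF, AcOH, THF, −78 °C
Reagents that add atoms: dimethylphenylsilane, C[SiH](C)c1ccccc1 (its silyl group is carried only in 13; 14 gains hydrogen alone)
Why: Copper hydride 1,4-hydrosilylation (conjugate reduction) takes only the α-methoxy enone, since the β-alkoxy enone is a deactivated vinylogous ester and the allyl group is no acceptor; buffered fluoride then protonates the enol silane at C5 from the face opposite the pseudoaxial 3a-allyl group, which sets 5R (methoxy cis to allyl) under kinetic control with no base present afterwards.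

## Compound list

1 | 3,4-dimethoxyphenol | COc1ccc(O)cc1OC | starting material
2 | allyl bromide (3-bromoprop-1-ene) | C=CCBr | starting material
3 | 4-(allyloxy)-1,2-dimethoxybenzene | C=CCOc1ccc(OC)c(OC)c1 | intermediate
4 | 2-allyl-4,5-dimethoxyphenol | C=CCc1cc(OC)c(OC)cc1O | intermediate
5 | 2-allyl-4,4,5-trimethoxycyclohexa-2,5-dien-1-one | C=CCC1=CC(OC)(OC)C(OC)=CC1=O | intermediate
6 | 5-bromo-1,2,3-trimethoxybenzene | COc1cc(Br)cc(OC)c1OC | starting material
7 | (E)-4,4,5,5-tetramethyl-2-(prop-1-en-1-yl)-1,3,2-dioxaborolane | C/C=C/B1OC(C)(C)C(C)(C)O1 | starting material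
8 | (E)-isoelemicin, 1,2,3-trimethoxy-5-[(E)-prop-1-en-1-yl]benzene | C/C=C/c1cc(OC)c(OC)c(OC)c1 | intermediate
9 | (2S,3S,3aR)-3a-allyl-5,6,6-trimethoxy-3-methyl-2-(3,4,5-trimethoxyphenyl)-2,3,3a,6-tetrahydro-1-benzofuran | C=CC[C@@]12C=C(OC)C(OC)(OC)C=C1O[C@H](c1cc(OC)c(OC)c(OC)c1)[C@H]2C | intermediate (not isolated)
10 | (2S,3S,3aR)-3a-allyl-5-methoxy-3-methyl-2-(3,4,5-trimethoxyphenyl)-3,3a-dihydro-1-benzofuran-6(2H)-one (aryl trans to methyl, methyl cis to allyl) | C=CC[C@@]12C=C(OC)C(=O)C=C1O[C@H](c1cc(OC)c(OC)c(OC)c1)[C@H]2C | intermediate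
11 | (6R)-6-allyl-3-hydroxy-6-[(1S,2S)-1-hydroxy-1-(3,4,5-trimethoxyphenyl)propan-2-yl]-4-methoxycyclohexa-2,4-dien-1-one | C=CC[C@]1(C=C(OC)C(O)=CC1=O)[C@H](C)[C@H](O)c1cc(OC)c(OC)c(OC)c1 | intermediate
12 | (2R,3S,3aR)-3a-allyl-5-methoxy-3-methyl-2-(3,4,5-trimethoxyphenyl)-3,3a-dihydro-1-benzofuran-6(2H)-one (aryl, methyl, allyl all cis) | C=CC[C@@]12C=C(OC)C(=O)C=C1O[C@@H](c1cc(OC)c(OC)c(OC)c1)[C@H]2C | intermediate
13 | (2R,3S,3aS)-3a-allyl-6-[dimethyl(phenyl)silyloxy]-5-methoxy-3-methyl-2-(3,4,5-trimethoxyphenyl)-2,3,3a,4-tetrahydro-1-benzofuran | C=CC[C@@]12CC(OC)=C(O[Si](C)(C)c3ccccc3)C=C1O[C@@H](c1cc(OC)c(OC)c(OC)c1)[C@H]2C | intermediate (not isolated)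
14 | (2R,3S,3aS,5R)-3a-allyl-5-methoxy-3-methyl-2-(3,4,5-trimethoxyphenyl)-3,3a,4,5-tetrahydro-1-benzofuran-6(2H)-one | C=CC[C@@]12C[C@@H](OC)C(=O)C=C1O[C@@H](c1cc(OC)c(OC)c(OC)c1)[C@H]2C | target

## Step count and risks

Total steps: 8. Longest linear sequence: 7 (steps 1, 2, 3, 5, 6, 7, 8; step 4 runs in parallel).

The three steps most likely to fail:

**Step 5** (new asymmetric variant). The risks are low enantioselectivity, competing carbon-terminated closure of the benzylic cation, and acid dimerisation of 8. The fallback sets out from 5 (with 8) and comes back at 10. The cycloaddition is run in its established racemic form (Me3SiOTf, 10 mol%, MeCN, −40 °C, aqueous work-up) to give the racemic trans cycloadduct F1. The enantiomers are then separated by preparative supercritical-fluid chromatography on a chiral amylose phase; the (2S,3S,3aR) enantiomer is 10.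

**Step 7** (inversion at a hindered, electron-rich benzylic carbinol). Ionisation, or activation of the enol oxygen instead of the alcohol, would both return 10, which can be sent through step 6 again. The fallback sets out from 11 and comes back at 12. MnO2 (CH2Cl2, rt) oxidises the benzylic alcohol to the aryl ketone F2. The ring is then closed reductively (BF3·OEt2, Et3SiH, CH2Cl2, −78 °C): the ketone closes onto the enol oxygen and takes hydride at C2 from the face away from the C3 methyl and the allyl group. This is the kinetic cis-2-aryl-3-methyl outcome known for five-membered aryl hemiketals at low temperature, so C2 is set by hydride delivery instead of by displacement.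

**Step 8** (C5 face selectivity; minor 1,2- or over-reduction). The fallback sets out from 12 and comes back at 14, and separates reduction from stereocontrol. K[HB(s-Bu)3] (THF, −78 °C) 1,4-reduction and aqueous work-up give 14 mixed with its 5-epimer F3. The mixture is converted with LiN(i-Pr)2 (THF, −78 °C) into the single α′-lithium enolate F4. This is protonated at −78 °C by 2,6-di-tert-butyl-4-methylphenol, a donor large enough to reach C5 only from the face opposite the allyl group.

## Further compounds

F1 | step 5 | racemic 10, i.e. 10 together with its enantiomer (2R,3R,3aS)-3a-allyl-5-methoxy-3-methyl-2-(3,4,5-trimethoxyphenyl)-3,3a-dihydro-1-benzofuran-6(2H)-one (enantiomer drawn) | C=CC[C@]12C=C(OC)C(=O)C=C1O[C@@H](c1cc(OC)c(OC)c(OC)c1)[C@@H]2C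
F2 | step 7 | (6S)-6-allyl-3-hydroxy-4-methoxy-6-[(2S)-1-oxo-1-(3,4,5-trimethoxyphenyl)propan-2-yl]cyclohexa-2,4-dien-1-one | C=CC[C@]1(C=C(OC)C(O)=CC1=O)[C@H](C)C(=O)c1cc(OC)c(OC)c(OC)c1
F3 | step 8 | (2R,3S,3aS,5S)-3a-allyl-5-methoxy-3-methyl-2-(3,4,5-trimethoxyphenyl)-3,3a,4,5-tetrahydro-1-benzofuran-6(2H)-one | C=CC[C@@]12C[C@H](OC)C(=O)C=C1O[C@@H](c1cc(OC)c(OC)c(OC)c1)[C@H]2C
F4 | step 8 | lithium (2R,3S,3aS)-3a-allyl-5-methoxy-3-methyl-2-(3,4,5-trimethoxyphenyl)-2,3,3a,4-tetrahydro-1-benzofuran-6-olate | C=CC[C@@]12CC(OC)=C(O[Li])C=C1O[C@@H](c1cc(OC)c(OC)c(OC)c1)[C@H]2C
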